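The structural feature behind the strategy: ring A holds three adjacent centres, C4 (quaternary, CH3 and CO2Me), C5 (ring-fusion H) and C10 (ring-fusion CH3), and nothing else (C1–C3 are CH2). Ring A is therefore treated as a reduced Diels–Alder ring (diene C10=C1–C2=C3, dienophile C4=C5) and ring B (C5–C10) as the tether ring.
Key disconnection: C3–C4 and C5–C10 go back to one acyclic (E)-2-methyl enoate/(E)-diene triene that already carries C6, C8 and C9.
Triene from nerol: Sharpless epoxidation and vinyl cuprate opening (C8, C9), hydroboration (C11–C12), alkyne carboalumination then Stille coupling (E-diene), proline-catalysed α-oxygenation (C6), Wittig reaction (E-enoate).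
Side chain: C12–C13 by Negishi coupling; C13–OOH by perhydrolysis with inversion of a Sharpless C13–C14 epoxide; C14=C15 by Julia–Kocienski olefination of the C13 peroxy aldehyde with a C15–C19 sulfone.
Ring order: rings A and B together in step 14; the butenolide ring last, by lactonisation in step 32.

Key step: step 14

Remark: labdane-type numbering is used (ring A = C1–C5 and C10, ring B = C5–C10, side chain C11–C19 with the lactone carbonyl as C19). On the key-step precursor and product a benzyl ether stands at C12–O, because it leaves in the same hydrogenation that saturates C1=C2.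

Step 1
Reactants: 1 nerol
Product: 2 (2S,3R)-2,3-epoxynerol
Conditions: Ti(OiPr)4 (10 mol %), L-(+)-diethyl tartrate (12 mol %), t-BuOOH, 4 Å sieves, CH2Cl2, −20 °C
Reagents that add atoms: tert-butyl hydroperoxide, CC(C)(C)OO
Why: Sharpless asymmetric epoxidation of the allylic alcohol, in which the L-(+)-tartrate titanium complex delivers oxygen to one face of the C2=C3 alkene and so fixes the future C8 (3R) and, before its inversion, C9 (2S), while the remote isopropylidene alkene is left alone.

Step 2
Reactants: 2 (2S,3R)-2,3-epoxynerol; 3 vinylmagnesium bromide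
Product: 4 (2R,3R)-2-ethenyl-3,7-dimethyloct-6-ene-1,3-diol
Conditions: CuI (15 mol %), THF, −40 → 0 °C; aq NH4Cl
Reagents that add atoms: vinylmagnesium bromide, C=C[Mg]Br
Why: Copper-catalysed Grignard opening of a 2,3-epoxy alcohol, an SN2 attack at C2 (C3 is fully substituted) with inversion, which sets C9 and leaves the tertiary C8 carbinol unchanged.

Step 3
Reactants: 4 (2R,3R)-2-ethenyl-3,7-dimethyloct-6-ene-1,3-diol
Product: 5 bis(triethylsilyl) ether of 4
Conditions: Et3SiOTf (2.5 equiv), 2,6-lutidine, CH2Cl2, −78 → 0 °C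
Reagents that add atoms: triethylsilyl triflate, CC[Si](CC)(CC)OS(=O)(=O)C(F)(F)F
Why: Silylation with the silyl triflate caps both the primary (future C10) and the hindered tertiary (C8) hydroxyl, so that no β-hydroxy aldehyde prone to retro-aldol cleavage appears later.

Step 4
Reactants: 5 bis(triethylsilyl) ether of 4
Product: 7 C12 primary alcohol, via B-alkyl-9-BBN adduct 6 (not isolated)
Conditions: 9-BBN (1.5 equiv), THF, 0 °C → rt; then aq NaOAc, 30 % H2O2, 0 °C
Reagents that add atoms: 9-borabicyclo[3.3.1]nonane, B1C2CCCC1CCC2 (boron stays only in 6); hydrogen peroxide, OO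
Why: Anti-Markovnikov hydroboration–oxidation, in which 9-BBN takes the monosubstituted vinyl group and not the trisubstituted alkene, and the buffered oxidation spares the silyl ethers.

Step 5
Reactants: 7 C12 primary alcohol
Product: 8 C12 benzyl ether
Conditions: NaH, BnBr, Bu4NI (cat.), THF, 0 °C → rt
Reagents that add atoms: benzyl bromide, BrCc1ccccc1
Why: Williamson etherification of the unhindered primary alkoxide, which should outrun silyl migration across the four-carbon spacer; benzyl is chosen because it survives the organoaluminium steps and is removed later by hydrogen.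

Step 6
Reactants: 8 C12 benzyl ether
Product: 9 C10 aldehyde
Conditions: (COCl)2 (4 equiv), DMSO (8 equiv), CH2Cl2, −78 → −30 °C; Et3N, −78 °C → rt
Reagents that add atoms: none
Why: Swern oxidation applied to a primary triethylsilyl ether, which is cleaved and oxidised in one operation while the tertiary silyl ether stays, so the aldehyde appears with C8–O still protected.

Step 7
Reactants: 9 C10 aldehyde
Product: 10 terminal alkyne C10≡C1
Conditions: dimethyl (1-diazo-2-oxopropyl)phosphonate, K2CO3, MeOH, 0 °C → rt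
Reagents that add atoms: dimethyl (1-diazo-2-oxopropyl)phosphonate, CC(=O)C(=[N+]=[N-])P(=O)(OC)OC
Why: Ohira–Bestmann (Seyferth–Gilbert) homologation turns the aldehyde into the alkyne under mild carbonate conditions that should keep the α-stereocentre C9 and the β-silyloxy group intact.

Step 8
Reactants: 10 terminal alkyne C10≡C1
Product: 12 (E)-iodoalkene, via alkenyldimethylalane 11 (not isolated)
Conditions: AlMe3 (3 equiv), Cp2ZrCl2 (0.5 equiv), H2O (1.5 equiv), CH2Cl2, −30 °C → rt; then I2, THF, −30 → 0 °C
Reagents that add atoms: trimethylaluminium, C[Al](C)C; iodine, II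
Why: Negishi zirconium-catalysed carboalumination adds methyl (to C10) and aluminium (to C1) syn across the alkyne, and iodinolysis with retention gives the (E)-iodoalkene in which C9 is trans to the future C2, the geometry the diene needs.

Step 9
Reactants: 12 (E)-iodoalkene
Product: 14 C5 aldehyde, via vicinal diol 13 (not isolated)
Conditions: OsO4 (2 mol %), NaIO4 (4 equiv), 2,6-lutidine, dioxane–H2O 3:1, rt
Reagents that add atoms: osmium tetroxide, O=[Os](=O)(=O)=O (oxygen carrier, reoxidised by sodium periodate, [Na+].[O-]I(=O)(=O)=O)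
Why: Lemieux–Johnson oxidative cleavage, in which the electron-rich isopropylidene alkene is dihydroxylated far faster than the hindered, iodine-deactivated alkene; it is done before the diene exists.

Step 10
Reactants: 14 C5 aldehyde; 15 methyl 2-(triphenylphosphoranylidene)propanoate
Product: 17 (E)-2-methyl enoate with C6–O–NHPh, via (6S)-α-aminoxy aldehyde 16 (not isolated)
Conditions: D-proline (20 mol %), PhNO (1.0 equiv), DMSO, rt, 30 min; then 15 (1.5 equiv), CH2Cl2, 0 °C → rt
Reagents that add atoms: nitrosobenzene, O=Nc1ccccc1; methyl 2-(triphenylphosphoranylidene)propanoate, COC(=O)C(C)=P(c1ccccc1)(c1ccccc1)c1ccccc1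
Why: Proline-catalysed enamine α-aminoxylation, in which D-proline directs nitrosobenzene to the face that gives the (S)-α-oxy aldehyde (C6), followed in the same flask by Wittig olefination with the stabilised ylide to give the (E)-trisubstituted enoate before the labile aldehyde can epimerise.

Step 11
Reactants: 17 (E)-2-methyl enoate with C6–O–NHPh
Product: 18 (6S)-γ-hydroxy (E)-2-methyl enoate
Conditions: Cu(OAc)2 (30 mol %), EtOH, rt
Reagents that add atoms: none
Why: Copper-catalysed cleavage of the O–N bond of the anilinooxy group frees the C6 hydroxyl without touching the iodoalkene or the enoate, whose E geometry prevents lactonisation.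

Step 12
Reactants: 18 (6S)-γ-hydroxy (E)-2-methyl enoate
Product: 19 C6 tert-butyldimethylsilyl ether
Conditions: t-BuMe2SiOTf, 2,6-lutidine, CH2Cl2, −78 °C
Reagents that add atoms: tert-butyldimethylsilyl triflate, CC(C)(C)[Si](C)(C)OS(=O)(=O)C(F)(F)F
Why: Silyl triflate protection of the allylic secondary alcohol gives the bulky C6 ether that later steers the cycloaddition by allylic strain.

Step 13
Reactants: 19 C6 tert-butyldimethylsilyl ether; 20 tributyl(vinyl)stannane
Product: 21 triene (key-step precursor)
Conditions: Pd2(dba)3 (2.5 mol %), AsPh3 (20 mol %), DMF, 40 °C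
Reagents that add atoms: tributyl(vinyl)stannane, C=C[Sn](CCCC)(CCCC)CCCC
Why: Stille coupling of the iodoalkene with retention of geometry completes the (E)-diene C10(CH3)=C1–C2=C3 under neutral conditions that the enoate and both silyl ethers tolerate.

Step 14
Reactants: 21 triene (key-step precursor)
Product: 22 trans-fused octalin (key-step product)
Conditions: Et2AlCl (2 equiv), CH2Cl2, −78 → 23 °C
Reagents that add atoms: none
Why: A concerted, suprafacial [4+2] cycloaddition joins C3 to C4 and C5 to C10; the closest known reaction type is the Lewis-acid-promoted intramolecular Diels–Alder reaction of 2,8,10-undecatrienoates to trans-decalins. Ring A closes as the six-membered cycloadduct ring and ring B as the six-membered ring defined by the four-atom C6–C9 tether between dienophile carbon C5 and diene terminus C10. The E enoate is copied into C4/C5 (CO2Me cis to H5, CH3 cis to C6), and because C9 sits outside and the methyl inside on the diene terminus, the ester-endo transition state gives the trans fusion (H5 anti to the C10 methyl). The face is fixed by the existing centres: allylic 1,3-strain with the C4 methyl holds H6 inside and the C6 silyloxy group equatorial, and the chair-like tether keeps the C8 silyloxy group and the C9 side chain equatorial, whereas the other face would put all three axial. The step therefore needs endo over exo selectivity and one π-face, secured by the Lewis-acid-enhanced ester-endo preference and by C6, C8 and C9. The inside methyl on C10 slows the reaction, which is why the ester is activated with Et2AlCl.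

Step 15
Reactants: 22 trans-fused octalin (key-step product)
Product: 23 saturated decalin C12 alcohol
Conditions: H2 (1 atm), Pd(OH)2/C, EtOAc, rt
Reagents that add atoms: none
Why: Catalytic hydrogenation saturates the cis-disubstituted C1=C2 alkene and hydrogenolyses the benzyl ether in one operation; no stereocentre is formed and the silyl ethers are stable in ethyl acetate.

Step 16
Reactants: 23 saturated decalin C12 alcohol
Product: 24 C12 iodide
Conditions: I2, PPh3, imidazole, CH2Cl2, 0 °C → rt
Reagents that add atoms: iodine, II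
Why: Appel-type iodination converts the only free (primary) hydroxyl into the iodide through its alkoxyphosphonium salt.

Step 17
Reactants: 25 but-2-yn-1-ol
Product: 27 (Z)-3-iodobut-2-en-1-ol, via cyclic alkenylalanate 26 (not isolated)
Conditions: NaAlH2(OCH2CH2OMe)2, THF, 0 °C → rt; then I2, THF, −78 °C
Reagents that add atoms: iodine, II
Why: Hydroxyl-directed trans-hydroalumination of the propargylic alcohol places aluminium on C3 in a five-membered alkoxyaluminate, and iodinolysis with retention gives the Z iodoalkene (iodine cis to CH2OH).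

Step 18
Reactants: 24 C12 iodide; 27 (Z)-3-iodobut-2-en-1-ol
Product: 29 (13Z)-allylic alcohol, via alkylzinc iodide 28 (not isolated)
Conditions: Zn dust, LiCl, THF, 40 °C; then 27 (1.5 equiv), Pd(OAc)2 (2 mol %), SPhos (4 mol %), THF, rt
Reagents that add atoms: (Z)-3-iodobut-2-en-1-ol, C/C(I)=C/CO; zinc, [Zn] (present only in 28)
Why: Zinc insertion into the primary iodide followed by Negishi sp3–sp2 coupling forms C12–C13 with retention of the alkene geometry; the alkylzinc tolerates the hindered ester and, under fast catalysis, the free hydroxyl.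

Step 19
Reactants: 29 (13Z)-allylic alcohol
Product: 30 (13S,14R)-13,14-epoxy C15 alcohol
Conditions: Ti(OiPr)4 (1.0 equiv), D-(−)-diethyl tartrate (1.2 equiv), t-BuOOH, 4 Å sieves, CH2Cl2, −20 °C
Reagents that add atoms: tert-butyl hydroperoxide, CC(C)(C)OO
Why: Sharpless asymmetric epoxidation under reagent control (the decalin centres are remote), in which D-(−)-tartrate gives the (13S,14R)-epoxide of this Z allylic alcohol, the mirror-image sense of step 1.

Step 20
Reactants: 30 (13S,14R)-13,14-epoxy C15 alcohol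
Product: 31 C15 4-methoxybenzyl ether
Conditions: NaH, 4-MeOC6H4CH2Cl, Bu4NI (cat.), THF–DMF, 0 °C
Reagents that add atoms: 4-methoxybenzyl chloride, COc1ccc(CCl)cc1
Why: Williamson etherification masks the primary hydroxyl as an ether that cannot take part as a neighbouring group in the epoxide opening and is removable later under neutral oxidative conditions.

Step 21
Reactants: 31 C15 4-methoxybenzyl ether
Product: 32 (13R,14R)-13-hydroperoxy 14-alcohol
Conditions: anhydrous H2O2 in Et2O (excess), H3PMo12O40 (5 mol %), rt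
Reagents that add atoms: hydrogen peroxide, OO
Why: Acid-catalysed perhydrolysis of the epoxide, in which H2O2 attacks the tertiary C13 (the carbon remote from the electron-withdrawing C15 ether) anti to the departing oxygen, so that the (13S)-epoxide gives the (13R)-hydroperoxide by inversion while C14 is unchanged.

Step 22
Reactants: 32 (13R,14R)-13-hydroperoxy 14-alcohol
Product: 33 2-methoxyprop-2-yl peroxide of 32
Conditions: 2-methoxypropene (1.2 equiv), PPTS (cat.), CH2Cl2, −20 °C; Et3N quench
Reagents that add atoms: 2-methoxypropene, COC(C)=C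
Why: Acid-catalysed addition of the hydroperoxide to the enol ether gives the monoperoxyketal, the more nucleophilic OOH reacting ahead of the hindered secondary C14 hydroxyl; the peroxide is now inert to the base of step 31.

Step 23
Reactants: 33 2-methoxyprop-2-yl peroxide of 32
Product: 34 14,15-diol peroxyketal
Conditions: DDQ, CH2Cl2–pH 7 buffer 10:1, 0 °C
Reagents that add atoms: none
Why: Oxidative cleavage of the 4-methoxybenzyl ether by DDQ in buffered wet solvent (water intercepts the oxocarbenium ion before the neighbouring hydroxyl can form an acetal) frees the diol without acid or reducing agents, which the peroxyketal would not survive.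

Step 24
Reactants: 34 14,15-diol peroxyketal
Product: 35 (13R)-α-peroxy aldehyde
Conditions: NaIO4, THF–pH 7 buffer, 0 °C
Reagents that add atoms: none
Why: Periodate glycol cleavage excises C15 and gives the non-enolisable C14 aldehyde next to the quaternary, peroxide-bearing C13.

Step 25
Reactants: 36 1-phenyl-1H-tetrazole-5-thiol; 37 2-chloro-N-methoxy-N-methylacetamide
Product: 38 N-methoxy-N-methyl-2-[(1-phenyl-1H-tetrazol-5-yl)sulfanyl]acetamide
Conditions: K2CO3, acetone, rt
Reagents that add atoms: 2-chloro-N-methoxy-N-methylacetamide, CON(C)C(=O)CCl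
Why: SN2 S-alkylation of the thiolate by the α-chloro amide installs the heteroaryl sulfur needed for the later olefination.

Step 26
Reactants: 38 N-methoxy-N-methyl-2-[(1-phenyl-1H-tetrazol-5-yl)sulfanyl]acetamide; 39 methyl propiolate
Product: 41 methyl 4-oxo-5-[(1-phenyl-1H-tetrazol-5-yl)sulfanyl]pent-2-ynoate, via lithium methyl propiolate 40 (not isolated)
Conditions: 39, LiN(SiMe3)2, THF, −78 °C; then 38, −78 → −40 °C; aq NH4Cl
Reagents that add atoms: methyl propiolate, C#CC(=O)OC
Why: Acylation of the weakly basic lithium acetylide by the Weinreb amide stops at the chelated tetrahedral intermediate and gives the ynone on work-up.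

Step 27
Reactants: 41 methyl 4-oxo-5-[(1-phenyl-1H-tetrazol-5-yl)sulfanyl]pent-2-ynoate
Product: 42 methyl (R)-4-hydroxy-5-[(1-phenyl-1H-tetrazol-5-yl)sulfanyl]pent-2-ynoate
Conditions: (S)-Alpine-Borane [B-isopinocampheyl-9-BBN from (−)-α-pinene] (1.5 equiv), THF, 0 °C → rt; MeCHO; HOCH2CH2NH2
Reagents that add atoms: none
Why: Midland reduction of the alkynyl ketone, in which the slim alkynyl group takes the small-group position of the boat-like transition state, so that the (S)-reagent delivers hydride to the face that gives the future C16 configuration (formally R here because of the sulfur substituent).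

Step 28
Reactants: 42 methyl (R)-4-hydroxy-5-[(1-phenyl-1H-tetrazol-5-yl)sulfanyl]pent-2-ynoate
Product: 43 tert-butyldimethylsilyl ether of 42
Conditions: t-BuMe2SiCl, imidazole, DMF, rt
Reagents that add atoms: tert-butyldimethylsilyl chloride, CC(C)(C)[Si](C)(C)Cl
Why: Silylation of the propargylic alcohol blocks lactonisation, so that the Z enoate of the next step stays open-chain until the end.

Step 29
Reactants: 43 tert-butyldimethylsilyl ether of 42
Product: 44 methyl (R,Z)-4-(tert-butyldimethylsilyloxy)-3-methyl-5-[(1-phenyl-1H-tetrazol-5-yl)sulfanyl]pent-2-enoate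
Conditions: Me2CuLi (from MeLi and CuI), THF, −78 °C; MeOH then aq NH4Cl at −78 °C
Reagents that add atoms: lithium dimethylcuprate, [Li+].C[Cu-]C (made in the flask from methyllithium, [Li]C, and CuI)
Why: Syn carbocupration of the ynoate and protonation at low temperature with retention give the β-methyl enoate in which C16 and the ester are cis (Z), the geometry required for butenolide closure.

Step 30
Reactants: 44 methyl (R,Z)-4-(tert-butyldimethylsilyloxy)-3-methyl-5-[(1-phenyl-1H-tetrazol-5-yl)sulfanyl]pent-2-enoate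
Product: 45 C15–C19 sulfone
Conditions: (NH4)6Mo7O24 (10 mol %), 30 % H2O2, EtOH, 0 °C → rt
Reagents that add atoms: hydrogen peroxide, OO
Why: Molybdate-catalysed oxidation takes the sulfide to the sulfone and leaves the electron-poor enoate alkene alone.

Step 31
Reactants: 35 (13R)-α-peroxy aldehyde; 45 C15–C19 sulfone
Product: 47 fully protected (14E,17Z)-seco ester, via potassiated sulfone 46 (not isolated)
Conditions: KN(SiMe3)2 added to 35 and 45, DME, −78 °C
Reagents that add atoms: C15–C19 sulfone 45, COC(=O)/C=C(C)\[C@H](CS(=O)(=O)c1nnnn1-c1ccccc1)O[Si](C)(C)C(C)(C)C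
Why: Julia–Kocienski olefination under Barbier conditions (the aldehyde cannot enolise), in which the sulfonyl carbanion is trapped as it forms and the Smiles rearrangement–elimination gives the E C14=C15 alkene, with C13 and C16 brought in unchanged.

Step 32
Reactants: 47 fully protected (14E,17Z)-seco ester
Product: 49 target compound CNP0128148.1, via seco hydroxy ester 48 (not isolated)
Conditions: 48 % aq HF–MeCN 1:19, 0 °C → rt
Reagents that add atoms: none
Why: Aqueous HF removes the three silyl ethers and hydrolyses the peroxyketal, and the freed C16 hydroxyl lactonises onto the Z enoate to close the butenolide; acid is used throughout because H16 of the butenolide is base-labile and no stereocentre is touched.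

Compound list
1 | nerol | CC(C)=CCC/C(C)=C\CO | starting material
2 | (2S,3R)-2,3-epoxynerol | CC(C)=CCC[C@@]1(C)O[C@H]1CO | intermediate
3 | vinylmagnesium bromide | C=C[Mg]Br | starting material
4 | (2R,3R)-2-ethenyl-3,7-dimethyloct-6-ene-1,3-diol | CC(C)=CCC[C@@](C)(O)[C@@H](CO)C=C | intermediate
5 | bis(triethylsilyl) ether of 4 (primary O of the future C10 and tertiary O of C8) | CC(C)=CCC[C@@](C)(O[Si](CC)(CC)CC)[C@@H](CO[Si](CC)(CC)CC)C=C | intermediate
6 | B-alkyl-9-BBN adduct of 5 (boron on the future C12) | CC(C)=CCC[C@@](C)(O[Si](CC)(CC)CC)[C@@H](CO[Si](CC)(CC)CC)CCB1C2CCCC1CCC2 | intermediate (not isolated)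
7 | C12 primary alcohol (both silyl ethers kept) | CC(C)=CCC[C@@](C)(O[Si](CC)(CC)CC)[C@@H](CO[Si](CC)(CC)CC)CCO | intermediate
8 | C12 benzyl ether of 7 | CC(C)=CCC[C@@](C)(O[Si](CC)(CC)CC)[C@@H](CO[Si](CC)(CC)CC)CCOCc1ccccc1 | intermediate
9 | C10 aldehyde with C8 OTES and C12 OBn | CC(C)=CCC[C@@](C)(O[Si](CC)(CC)CC)[C@@H](C=O)CCOCc1ccccc1 | intermediate
10 | terminal alkyne C10≡C1 | CC(C)=CCC[C@@](C)(O[Si](CC)(CC)CC)[C@@H](C#C)CCOCc1ccccc1 | intermediate
11 | (E)-alkenyldimethylalane (methyl on C10, aluminium on C1) | CC(C)=CCC[C@@](C)(O[Si](CC)(CC)CC)[C@@H](/C(C)=C/[Al](C)C)CCOCc1ccccc1 | intermediate (not isolated)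
12 | (E)-iodoalkene C9–C10(CH3)=C1H–I | CC(C)=CCC[C@@](C)(O[Si](CC)(CC)CC)[C@@H](/C(C)=C/I)CCOCc1ccccc1 | intermediate
13 | vicinal diol from the isopropylidene alkene of 12 (carbinol epimers) | CC(C)(O)C(O)CC[C@@](C)(O[Si](CC)(CC)CC)[C@@H](/C(C)=C/I)CCOCc1ccccc1 | intermediate (not isolated)
14 | C5 aldehyde | O=CCC[C@@](C)(O[Si](CC)(CC)CC)[C@@H](/C(C)=C/I)CCOCc1ccccc1 | intermediate
15 | methyl 2-(triphenylphosphoranylidene)propanoate | COC(=O)C(C)=P(c1ccccc1)(c1ccccc1)c1ccccc1 | starting material
16 | (6S)-α-(N-phenylaminooxy) aldehyde | O=C[C@@H](ONc1ccccc1)C[C@@](C)(O[Si](CC)(CC)CC)[C@@H](/C(C)=C/I)CCOCc1ccccc1 | intermediate (not isolated)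
17 | (E)-2-methyl enoate with C6–O–NHPh | COC(=O)/C(C)=C/[C@@H](ONc1ccccc1)C[C@@](C)(O[Si](CC)(CC)CC)[C@@H](/C(C)=C/I)CCOCc1ccccc1 | intermediate
18 | (6S)-γ-hydroxy (E)-2-methyl enoate | COC(=O)/C(C)=C/[C@@H](O)C[C@@](C)(O[Si](CC)(CC)CC)[C@@H](/C(C)=C/I)CCOCc1ccccc1 | intermediate
19 | C6 tert-butyldimethylsilyl ether of 18 | COC(=O)/C(C)=C/[C@@H](O[Si](C)(C)C(C)(C)C)C[C@@](C)(O[Si](CC)(CC)CC)[C@@H](/C(C)=C/I)CCOCc1ccccc1 | intermediate
20 | tributyl(vinyl)stannane | C=C[Sn](CCCC)(CCCC)CCCC | starting material
21 | triene, key-step precursor: (E)-2-methyl enoate and (E)-diene, C6 OTBS, C8 OTES, C12 OBn | COC(=O)/C(C)=C/[C@@H](O[Si](C)(C)C(C)(C)C)C[C@@](C)(O[Si](CC)(CC)CC)[C@@H](/C(C)=C/C=C)CCOCc1ccccc1 | intermediate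
22 | trans-fused octalin, key-step product, with C1=C2 | COC(=O)[C@]1(C)CC=C[C@@]2(C)[C@H]1[C@@H](O[Si](C)(C)C(C)(C)C)C[C@@](C)(O[Si](CC)(CC)CC)[C@@H]2CCOCc3ccccc3 | intermediate
23 | saturated decalin C12 alcohol | COC(=O)[C@]1(C)CCC[C@@]2(C)[C@H]1[C@@H](O[Si](C)(C)C(C)(C)C)C[C@@](C)(O[Si](CC)(CC)CC)[C@@H]2CCO | intermediate
24 | C12 iodide | COC(=O)[C@]1(C)CCC[C@@]2(C)[C@H]1[C@@H](O[Si](C)(C)C(C)(C)C)C[C@@](C)(O[Si](CC)(CC)CC)[C@@H]2CCI | intermediate
25 | but-2-yn-1-ol | CC#CCO | starting material
26 | cyclic sodium alkenylalanate from 25 | [Na+].CC1=CCO[Al-]1(OCCOC)OCCOC | intermediate (not isolated)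
27 | (Z)-3-iodobut-2-en-1-ol | C/C(I)=C/CO | intermediate
28 | C12 alkylzinc iodide | COC(=O)[C@]1(C)CCC[C@@]2(C)[C@H]1[C@@H](O[Si](C)(C)C(C)(C)C)C[C@@](C)(O[Si](CC)(CC)CC)[C@@H]2CC[Zn]I | intermediate (not isolated)
29 | (13Z)-allylic alcohol C12–C13(CH3)=C14H–C15H2OH | COC(=O)[C@]1(C)CCC[C@@]2(C)[C@H]1[C@@H](O[Si](C)(C)C(C)(C)C)C[C@@](C)(O[Si](CC)(CC)CC)[C@@H]2CC/C(C)=C\CO | intermediate
30 | (13S,14R)-13,14-epoxy C15 alcohol | COC(=O)[C@]1(C)CCC[C@@]2(C)[C@H]1[C@@H](O[Si](C)(C)C(C)(C)C)C[C@@](C)(O[Si](CC)(CC)CC)[C@@H]2CC[C@]3(C)O[C@@H]3CO | intermediate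
31 | C15 4-methoxybenzyl ether of 30 | COC(=O)[C@]1(C)CCC[C@@]2(C)[C@H]1[C@@H](O[Si](C)(C)C(C)(C)C)C[C@@](C)(O[Si](CC)(CC)CC)[C@@H]2CC[C@]3(C)O[C@@H]3COCc4ccc(OC)cc4 | intermediate
32 | (13R,14R)-13-hydroperoxy 14-alcohol | COC(=O)[C@]1(C)CCC[C@@]2(C)[C@H]1[C@@H](O[Si](C)(C)C(C)(C)C)C[C@@](C)(O[Si](CC)(CC)CC)[C@@H]2CC[C@](C)([C@H](O)COCc3ccc(OC)cc3)OO | intermediate
33 | 2-methoxyprop-2-yl peroxide (peroxyketal) of 32 | COC(=O)[C@]1(C)CCC[C@@]2(C)[C@H]1[C@@H](O[Si](C)(C)C(C)(C)C)C[C@@](C)(O[Si](CC)(CC)CC)[C@@H]2CC[C@](C)([C@H](O)COCc3ccc(OC)cc3)OOC(C)(C)OC | intermediate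
34 | 14,15-diol peroxyketal | COC(=O)[C@]1(C)CCC[C@@]2(C)[C@H]1[C@@H](O[Si](C)(C)C(C)(C)C)C[C@@](C)(O[Si](CC)(CC)CC)[C@@H]2CC[C@](C)([C@H](O)CO)OOC(C)(C)OC | intermediate
35 | (13R)-α-peroxy aldehyde (C14 aldehyde) | COC(=O)[C@]1(C)CCC[C@@]2(C)[C@H]1[C@@H](O[Si](C)(C)C(C)(C)C)C[C@@](C)(O[Si](CC)(CC)CC)[C@@H]2CC[C@](C)(C=O)OOC(C)(C)OC | intermediate
36 | 1-phenyl-1H-tetrazole-5-thiol | Sc1nnnn1-c1ccccc1 | starting material
37 | 2-chloro-N-methoxy-N-methylacetamide | CON(C)C(=O)CCl | starting material
38 | N-methoxy-N-methyl-2-[(1-phenyl-1H-tetrazol-5-yl)sulfanyl]acetamide | CON(C)C(=O)CSc1nnnn1-c1ccccc1 | intermediate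
39 | methyl propiolate | C#CC(=O)OC | starting material
40 | lithium methyl propiolate | [Li]C#CC(=O)OC | intermediate (not isolated)
41 | methyl 4-oxo-5-[(1-phenyl-1H-tetrazol-5-yl)sulfanyl]pent-2-ynoate | COC(=O)C#CC(=O)CSc1nnnn1-c1ccccc1 | intermediate
42 | methyl (R)-4-hydroxy-5-[(1-phenyl-1H-tetrazol-5-yl)sulfanyl]pent-2-ynoate | COC(=O)C#C[C@@H](O)CSc1nnnn1-c1ccccc1 | intermediate
43 | tert-butyldimethylsilyl ether of 42 | COC(=O)C#C[C@@H](O[Si](C)(C)C(C)(C)C)CSc1nnnn1-c1ccccc1 | intermediate
44 | methyl (R,Z)-4-(tert-butyldimethylsilyloxy)-3-methyl-5-[(1-phenyl-1H-tetrazol-5-yl)sulfanyl]pent-2-enoate | COC(=O)/C=C(C)\[C@H](CSc1nnnn1-c1ccccc1)O[Si](C)(C)C(C)(C)C | intermediate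
45 | C15–C19 sulfone: methyl (R,Z)-4-(tert-butyldimethylsilyloxy)-3-methyl-5-[(1-phenyl-1H-tetrazol-5-yl)sulfonyl]pent-2-enoate | COC(=O)/C=C(C)\[C@H](CS(=O)(=O)c1nnnn1-c1ccccc1)O[Si](C)(C)C(C)(C)C | intermediate
46 | potassiated sulfone (carbanion at C15) | [K+].COC(=O)/C=C(C)\[C@H]([CH-]S(=O)(=O)c1nnnn1-c1ccccc1)O[Si](C)(C)C(C)(C)C | intermediate (not isolated)
47 | fully protected (14E,17Z)-seco ester: C6 OTBS, C8 OTES, C13 peroxyketal, C16 OTBS | COC(=O)[C@]1(C)CCC[C@@]2(C)[C@H]1[C@@H](O[Si](C)(C)C(C)(C)C)C[C@@](C)(O[Si](CC)(CC)CC)[C@@H]2CC[C@](C)(/C=C/[C@H](O[Si](C)(C)C(C)(C)C)/C(C)=C\C(=O)OC)OOC(C)(C)OC | intermediate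
48 | seco hydroxy ester (all protecting groups removed, lactone still open) | COC(=O)[C@]1(C)CCC[C@@]2(C)[C@H]1[C@@H](O)C[C@@](C)(O)[C@@H]2CC[C@](C)(/C=C/[C@H](O)/C(C)=C\C(=O)OC)OO | intermediate (not isolated)
49 | CNP0128148.1, (4R,5R,6S,8R,9R,10S,13R,16S) | COC(=O)[C@]1(C)CCC[C@@]2(C)[C@H]1[C@@H](O)C[C@@](C)(O)[C@@H]2CC[C@](C)(/C=C/[C@@H]1OC(=O)C=C1C)OO | target

Total step count: 32. Longest linear sequence: 25 steps (steps 1–16, 18–24, 31 and 32); steps 17 and 25–30 make the two side-chain building blocks.

Steps most likely to fail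

Step 14 (intramolecular Diels–Alder reaction). The cycloaddition may be slow, because the inside methyl on C10 disfavours the s-cis diene. Selectivity may leak through the exo (cis-fused) transition state, helped by the 1,3-diaxial C8/C10 methyl pair that the trans chair has to accept. The Lewis acid may also isomerise or oligomerise the diene. The fallback keeps the disconnection but changes the activating group of the dienophile to an aldehyde, which is a stronger and more endo-selective dienophile under Lewis acid. It sets out from 21 and comes back at 22. The enoate 21 would be reduced with i-Bu2AlH (CH2Cl2, −78 °C) to the allylic alcohol F1 and oxidised with MnO2 to the (E)-2-methyl enal F2. Cyclisation with Me2AlCl at −78 °C would give the trans-fused octalin aldehyde F3. Pinnick oxidation (NaClO2, NaH2PO4, 2-methylbut-2-ene) would give the acid F4, and Me3SiCHN2 in MeOH–toluene would give 22.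

Step 21 (epoxide perhydrolysis). The tertiary C13–O bond may ionise before H2O2 attacks, which would erode the inversion, and the heteropoly acid may also cleave the silyl or 4-methoxybenzyl ethers. The fallback drops substitution at C13 for a Schenck ene reaction; it gives up control of C13, so the C13 epimers must be separated. It sets out from 24 (through its zinc reagent 28) and comes back at 35. Negishi coupling of 28 with (E)-2-bromobut-2-ene under the catalyst of step 18 would give the trisubstituted alkene F5. Photo-oxygenation (O2, tetraphenylporphyrin, visible light, CH2Cl2, 0 °C) would give the tertiary allylic hydroperoxide F6 as both C13 epimers; the regioisomeric secondary hydroperoxides would be removed by chromatography. Protection with 2-methoxypropene and PPTS would give the peroxyketal F7. Ozonolysis of the vinyl group (O3, CH2Cl2, −78 °C; Me2S) would give 35 together with its C13 epimer, to be separated by HPLC there or after step 31.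

Step 31 (Julia–Kocienski olefination). The sulfonyl carbanion may expel its β-silyloxy group or attack a peroxide oxygen before it adds to the hindered, α-quaternary aldehyde. The fallback joins the halves by cross-metathesis; it sets out from 35 and 45 and comes back at 47. Wittig methylenation of 35 (Ph3P=CH2, THF, −78 → 0 °C) would give the vinyl peroxyketal F8. Julia–Kocienski methylenation of 45 with formaldehyde, an unhindered electrophile that traps the carbanion at once (KN(SiMe3)2, paraformaldehyde, THF, −78 °C), would give the C15–C19 terminal alkene F9. Cross-metathesis of F8 with F9 using the second-generation Hoveyda–Grubbs catalyst (C31H38Cl2N2ORu, CH2Cl2, 40 °C) should give the E alkene 47, which goes on to step 32.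

Further compounds
F1 | step 14 | (E)-2-methyl allylic alcohol from reduction of the ester of 21 | OC/C(C)=C/[C@@H](O[Si](C)(C)C(C)(C)C)C[C@@](C)(O[Si](CC)(CC)CC)[C@@H](/C(C)=C/C=C)CCOCc1ccccc1
F2 | step 14 | (E)-2-methyl enal triene | O=C/C(C)=C/[C@@H](O[Si](C)(C)C(C)(C)C)C[C@@](C)(O[Si](CC)(CC)CC)[C@@H](/C(C)=C/C=C)CCOCc1ccccc1
F3 | step 14 | trans-fused octalin C4 aldehyde | O=C[C@]1(C)CC=C[C@@]2(C)[C@H]1[C@@H](O[Si](C)(C)C(C)(C)C)C[C@@](C)(O[Si](CC)(CC)CC)[C@@H]2CCOCc3ccccc3
F4 | step 14 | trans-fused octalin C4 carboxylic acid | OC(=O)[C@]1(C)CC=C[C@@]2(C)[C@H]1[C@@H](O[Si](C)(C)C(C)(C)C)C[C@@](C)(O[Si](CC)(CC)CC)[C@@H]2CCOCc3ccccc3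
F5 | step 21 | (E)-trisubstituted alkene C12–C13(CH3)=C14H–CH3 | COC(=O)[C@]1(C)CCC[C@@]2(C)[C@H]1[C@@H](O[Si](C)(C)C(C)(C)C)C[C@@](C)(O[Si](CC)(CC)CC)[C@@H]2CC/C(C)=C/C
F6 | step 21 | tertiary allylic hydroperoxide with a vinyl group on C13 (both C13 epimers) | COC(=O)[C@]1(C)CCC[C@@]2(C)[C@H]1[C@@H](O[Si](C)(C)C(C)(C)C)C[C@@](C)(O[Si](CC)(CC)CC)[C@@H]2CCC(C)(C=C)OO
F7 | step 21 | 2-methoxyprop-2-yl peroxide of F6 (both C13 epimers) | COC(=O)[C@]1(C)CCC[C@@]2(C)[C@H]1[C@@H](O[Si](C)(C)C(C)(C)C)C[C@@](C)(O[Si](CC)(CC)CC)[C@@H]2CCC(C)(C=C)OOC(C)(C)OC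
F8 | step 31 | (13R)-vinyl peroxyketal | COC(=O)[C@]1(C)CCC[C@@]2(C)[C@H]1[C@@H](O[Si](C)(C)C(C)(C)C)C[C@@](C)(O[Si](CC)(CC)CC)[C@@H]2CC[C@](C)(C=C)OOC(C)(C)OC
F9 | step 31 | methyl (S,Z)-4-(tert-butyldimethylsilyloxy)-3-methylhexa-2,5-dienoate | C=C[C@H](O[Si](C)(C)C(C)(C)C)/C(C)=C\C(=O)OC
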